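Everything rests on disconnecting the two carbinol O–acetyl bonds at C3 and C5 of the heptane chain. In one operation a ruthenium catalyst epimerises every free carbinol while a lipase acetylates only (R) centres, so all stereoisomers of a 1,7-diarylheptane-3,5-diol should converge on the C2-symmetric (3R,5R)-diacetate, both stereocentres and both ester bonds being set together. The feature exploited is that C3 and C5 are like-configured secondary carbinol carbons of an acyclic chain, with C3–O already carrying the acetyl of the target; the two catechol rings are remote bystanders and no ring is closed. The precursor is the stereorandom diol with all four phenols benzylated. Removing either homotopic acetate, then debenzylation, completes the synthesis.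

Key step: step 4

Remark: the lipase is taken to be the W104A variant of Candida antarctica lipase B (widened stereospecificity pocket), and the boron chelates of step 1 are drawn as dibutoxyboron diketonates.

Step 1
Reactants: 1 pentane-2,4-dione; 2 3,4-bis(benzyloxy)benzaldehyde (2 equiv)
Product: 5 (1E,6E)-1,7-bis[3,4-bis(benzyloxy)phenyl]hepta-1,6-diene-3,5-dione, via dibutoxyboron chelate of pentane-2,4-dione 3 (not isolated), via dibutoxyboron chelate of the dienedione 4 (not isolated)
Conditions: B2O3, B(OBu)3, n-BuNH2 (cat.), EtOAc, 70 °C; then 0.4 M HCl, 60 °C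
Reagents that add atoms: none
Why: Boron-templated double aldol condensation, in which chelation of the 1,3-diketone blocks Knoevenagel reaction at C3 and directs the amine-catalysed condensation and dehydration with two molecules of 2 to the terminal methyl groups, giving the (E,E)-dienedione after acid hydrolysis of the chelate; no stereocentre is formed.

Step 2
Reactants: 5 (1E,6E)-1,7-bis[3,4-bis(benzyloxy)phenyl]hepta-1,6-diene-3,5-dione
Product: 6 1,7-bis[3,4-bis(benzyloxy)phenyl]heptane-3,5-dione
Conditions: H2 (1 atm), 10% Pd/C, Ph2S (cat.), THF, rt
Reagents that add atoms: none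
Why: Catalytic hydrogenation over palladium poisoned with Ph2S should saturate only the two conjugated C=C bonds, since the sulfide suppresses hydrogenolysis of the aryl benzyl ethers and leaves the ketones alone; no stereocentre is formed.

Step 3
Reactants: 6 1,7-bis[3,4-bis(benzyloxy)phenyl]heptane-3,5-dione
Product: 7 1,7-bis[3,4-bis(benzyloxy)phenyl]heptane-3,5-diol as the mixture of racemic anti plus meso syn isomers
Conditions: NaBH4 (excess), MeOH/THF, 0 °C to rt
Reagents that add atoms: none
Why: Borohydride reduction of both ketones of the 1,3-diketone without any stereocontrol, which is acceptable because step 4 is stereoconvergent and consumes every diol stereoisomer.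

Step 4
Reactants: 7 1,7-bis[3,4-bis(benzyloxy)phenyl]heptane-3,5-diol (stereoisomer mixture); 8 isopropenyl acetate (3 equiv)
Product: 10 (3R,5R)-1,7-bis[3,4-bis(benzyloxy)phenyl]heptane-3,5-diyl diacetate, via C5-epimeric (3R)-monoacetate 9 (not isolated)
Conditions: (C5Ph5)Ru(CO)2Cl (cat.), KOtBu (cat.), immobilised Candida antarctica lipase B W104A variant, Na2CO3, toluene, 50 °C, Ar
Reagents that add atoms: isopropenyl acetate 8, CC(=C)OC(C)=O
Why: Proposed new method: KOtBu converts (C5Ph5)Ru(CO)2Cl into its tert-butoxide, which exchanges with a free carbinol of 7; β-hydride elimination gives a ruthenium hydride that keeps the ketone bound and returns hydride to either face, so every unacylated centre (in the diols and in monoacetate 9) equilibrates between (R) and (S). In parallel the catalytic serine of the lipase is acetylated by 8 (acetone leaves, which makes the transfer irreversible) and passes acetyl only to a carbinol whose unbranched arylethyl chain sits in the widened stereospecificity pocket while the β-oxygenated chain points to the active-site entrance, which is the (R) arrangement at C3 and at C5; an acetylated centre has no O–H left to form the ruthenium alkoxide and is thereby locked. The closest known reaction type is the combined lipase and ruthenium dynamic kinetic asymmetric transformation of short symmetric diols such as pentane-2,4-diol and hexane-2,5-diol, which has not been extended to carbinols carrying two long chains. No ring is closed, and the two new stereocentres C3 and C5 are both set by the enzyme (catalyst control), the acyclic substrate contributing no bias of its own. The step needs (R)-selective acylation at both stages and epimerisation of the syn monoacetate faster than its 1,3-acetyl migration, which would place acetate on an (S) centre and leak to the meso diacetate; the substrate helps because the two chains flanking each carbinol differ at the β-carbon (CH2 versus CH–O), and the base is kept catalytic with Na2CO3 as buffer to slow migration. Any meso diacetate is a diastereomer of 10 and should be removable by chromatography or crystallisation.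

Step 5
Reactants: 10 (3R,5R)-1,7-bis[3,4-bis(benzyloxy)phenyl]heptane-3,5-diyl diacetate
Product: 11 (3R,5R)-1,7-bis[3,4-bis(benzyloxy)phenyl]-5-hydroxyheptan-3-yl acetate
Conditions: immobilised Candida antarctica lipase B W104A variant, n-BuOH (5 equiv), MTBE, 40 °C, stopped at partial conversion; recovered 10 resubmitted
Reagents that add atoms: none
Why: Lipase-catalysed alcoholysis is the reverse of the acyl transfer of step 4, so the same variant should pass one acetyl group of 10 to butan-1-ol; the two acetates are homotopic through the C2 axis, so either cleavage gives the same monoacetate, 1,3-acetyl migration in 11 is degenerate for the same reason, and the stereocentres are untouched because the ruthenium catalyst has been removed.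

Step 6
Reactants: 11 (3R,5R)-1,7-bis[3,4-bis(benzyloxy)phenyl]-5-hydroxyheptan-3-yl acetate
Product: 12 (3R,5R)-1,7-bis(3,4-dihydroxyphenyl)-5-hydroxyheptan-3-yl acetate
Conditions: H2 (1 atm), 10% Pd/C, EtOAc/EtOH, rt
Reagents that add atoms: none
Why: Neutral hydrogenolysis of the four aryl benzyl ethers over Pd/C should free both catechols without touching the secondary acetate, the secondary alcohol or the two stereocentres, neither of which is benzylic.

Compound list
1 | pentane-2,4-dione | CC(=O)CC(C)=O | starting material
2 | 3,4-bis(benzyloxy)benzaldehyde | O=Cc1ccc(OCc2ccccc2)c(OCc2ccccc2)c1 | starting material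
3 | dibutoxyboron chelate of pentane-2,4-dione (2,2-dibutoxy-4,6-dimethyl-1,3,2-dioxaborinine chelate) | CC1=CC(C)=[O+][B-](OCCCC)(OCCCC)O1 | intermediate (not isolated)
4 | dibutoxyboron chelate of (1E,6E)-1,7-bis[3,4-bis(benzyloxy)phenyl]hepta-1,6-diene-3,5-dione | CCCCO[B-]1(OCCCC)OC(/C=C/c2ccc(OCc3ccccc3)c(OCc3ccccc3)c2)=CC(/C=C/c2ccc(OCc3ccccc3)c(OCc3ccccc3)c2)=[O+]1 | intermediate (not isolated)
5 | (1E,6E)-1,7-bis[3,4-bis(benzyloxy)phenyl]hepta-1,6-diene-3,5-dione (largely enolised) | O=C(/C=C/c1ccc(OCc2ccccc2)c(OCc2ccccc2)c1)CC(=O)/C=C/c1ccc(OCc2ccccc2)c(OCc2ccccc2)c1 | intermediate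
6 | 1,7-bis[3,4-bis(benzyloxy)phenyl]heptane-3,5-dione | O=C(CCc1ccc(OCc2ccccc2)c(OCc2ccccc2)c1)CC(=O)CCc1ccc(OCc2ccccc2)c(OCc2ccccc2)c1 | intermediate
7 | 1,7-bis[3,4-bis(benzyloxy)phenyl]heptane-3,5-diol, racemic anti plus meso syn mixture | OC(CCc1ccc(OCc2ccccc2)c(OCc2ccccc2)c1)CC(O)CCc1ccc(OCc2ccccc2)c(OCc2ccccc2)c1 | intermediate
8 | isopropenyl acetate | CC(=C)OC(C)=O | starting material
9 | (3R)-1,7-bis[3,4-bis(benzyloxy)phenyl]-5-hydroxyheptan-3-yl acetate, both C5 epimers | CC(=O)O[C@H](CCc1ccc(OCc2ccccc2)c(OCc2ccccc2)c1)CC(O)CCc1ccc(OCc2ccccc2)c(OCc2ccccc2)c1 | intermediate (not isolated)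
10 | (3R,5R)-1,7-bis[3,4-bis(benzyloxy)phenyl]heptane-3,5-diyl diacetate | CC(=O)O[C@H](CCc1ccc(OCc2ccccc2)c(OCc2ccccc2)c1)C[C@H](OC(C)=O)CCc1ccc(OCc2ccccc2)c(OCc2ccccc2)c1 | intermediate
11 | (3R,5R)-1,7-bis[3,4-bis(benzyloxy)phenyl]-5-hydroxyheptan-3-yl acetate | CC(=O)O[C@H](CCc1ccc(OCc2ccccc2)c(OCc2ccccc2)c1)C[C@H](O)CCc1ccc(OCc2ccccc2)c(OCc2ccccc2)c1 | intermediate
12 | (3R,5R)-1,7-bis(3,4-dihydroxyphenyl)-5-hydroxyheptan-3-yl acetate | CC(=O)O[C@H](CCc1ccc(O)c(O)c1)C[C@H](O)CCc1ccc(O)c(O)c1 | target

Total step count: 6
Longest linear sequence: 6 steps (1 and 2 to 12)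

Steps most likely to fail

Step 4 (proposed new method). The lipase may not accept, or may not discriminate, a carbinol flanked by two long chains, so acyl transfer could be slow or unselective. Acetyl migration in the syn monoacetate may also compete with epimerisation, leaving stereoconvergence incomplete. The fallback uses known chemistry and sets out from diketone 6. Asymmetric hydrogenation of the Noyori type with RuCl2[(R)-BINAP] (H2 under pressure, MeOH/CH2Cl2, 50 °C) uses the ligand antipode that reduces pentane-2,4-dione to its (R,R)-diol. It should give (3R,5R)-1,7-bis[3,4-bis(benzyloxy)phenyl]heptane-3,5-diol F1, with both centres under catalyst control and the benzyl ethers untouched. Exhaustive acetylation (Ac2O, pyridine, DMAP cat., CH2Cl2, rt) then returns to the route at diacetate 10.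

Step 5. The first and the second alcoholysis may not differ in rate, so over-cleavage to the diol F1 or stalling would leave only a statistical share of monoacetate per pass. The fallback sets out from diacetate 10 and replaces partial removal by selective installation. Complete methanolysis (K2CO3 cat., MeOH/THF, rt) gives the diol F1. Trimethyl orthoacetate (PPTS cat., CH2Cl2, rt) converts it into the cyclic orthoester (4R,6R)-4,6-bis{2-[3,4-bis(benzyloxy)phenyl]ethyl}-2-methoxy-2-methyl-1,3-dioxane F2. Mild hydrolysis (aqueous AcOH, rt) opens F2 to a single monoacetate, because its two ring oxygens are related by the C2 axis. This returns to the route at monoacetate 11.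

Step 2. Hydrogenolysis of aryl benzyl ethers may accompany alkene saturation, or saturation may stop short on the poisoned catalyst. The fallback sets out from pentane-2,4-dione 1, bypasses steps 1 and 2, and never contains an alkene. The dianion of 1 (LiN(iPr)2, 2 equiv, THF, 0 °C) is alkylated at the terminal carbon with commercial 3,4-bis(benzyloxy)benzyl chloride (ClCc1ccc(OCc2ccccc2)c(OCc2ccccc2)c1) to give 6-[3,4-bis(benzyloxy)phenyl]hexane-2,4-dione F3. A second dianion formation, which should occur at the remaining methyl group, and a second alkylation with the same chloride return to the route at diketone 6.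

Further compounds
F1 | step 4 | (3R,5R)-1,7-bis[3,4-bis(benzyloxy)phenyl]heptane-3,5-diol | O[C@H](CCc1ccc(OCc2ccccc2)c(OCc2ccccc2)c1)C[C@H](O)CCc1ccc(OCc2ccccc2)c(OCc2ccccc2)c1
F2 | step 5 | (4R,6R)-4,6-bis{2-[3,4-bis(benzyloxy)phenyl]ethyl}-2-methoxy-2-methyl-1,3-dioxane | COC1(C)O[C@H](CCc2ccc(OCc3ccccc3)c(OCc3ccccc3)c2)C[C@H](O1)CCc2ccc(OCc3ccccc3)c(OCc3ccccc3)c2
F3 | step 2 | 6-[3,4-bis(benzyloxy)phenyl]hexane-2,4-dione | CC(=O)CC(=O)CCc1ccc(OCc2ccccc2)c(OCc2ccccc2)c1
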